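**Retrosynthetic overview**

- The target is disconnected at the C3 ester (Yamaguchi acylation of the cis C3 alcohol with (Z)-4-acetoxy-2-methylbut-2-enoic acid, made from 3-methylfuran-2(5H)-one, whose ring locks the Z geometry) and at a 4-methoxybenzyl ether on the C6 phenol.
- The cis alcohol comes from an acyclic (1S,2S)-diol on a 5-acetyl-2,4-difluorophenyl ring by a one-flask double SNAr: the C2 alkoxide closes ring B (the dihydrofuran) by forming O1–C7a, then 4-methoxybenzyl oxide replaces the fluoride at C6. Ring A (the benzene ring) is carried from the start; ring B is the only ring formed.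
- Enabling feature: the C5 acetyl carbonyl on ring A is para to C7a and ortho to C6, so it stabilises both anionic σ-complexes. The C2 hydroxyl sits two atoms from C3a, so it can only close a five-membered ring onto C7a.
- The diol comes from Stille acetylation of the aryl bromide, preceded by a hydroxy-directed singlet-oxygen ene reaction of an (R)-allylic alcohol (C3 controls C2 and the isopropenyl group is unveiled), itself made by enantioselective aryl transfer from 1,5-dibromo-2,4-difluorobenzene to prenal.

Key step: step 4

Assumption: the sense of induction of (2S)-(−)-3-exo-morpholinoisoborneol in aryl transfer is taken to be the same as in its alkylzinc additions (Si-face delivery); should it prove opposite, the (+)-ligand is used in step 1 with no other change.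

**Step 1**
Reactants: 1 1,5-dibromo-2,4-difluorobenzene; 2 3-methylbut-2-enal (prenal)
Product: 6 (R)-1-(5-bromo-2,4-difluorophenyl)-3-methylbut-2-en-1-ol, via aryllithium 3 (not isolated), via arylzinc chloride 4 (not isolated), via arylbutylzinc 5 (not isolated)
Conditions: 1 (2 equiv), n-BuLi (2 equiv), t-BuOMe, −78 °C; ZnCl2 (2 equiv), −78 → 0 °C; n-BuLi (2 equiv); N,N,N′,N′-tetraethylethylenediamine; (2S)-(−)-3-exo-morpholinoisoborneol (5 mol %), 2 (1 equiv), toluene, 0 °C; aqueous work-up
Reagents that add atoms: none
Why: Catalytic enantioselective aryl transfer from a mixed arylbutylzinc reagent to an enal under amino alcohol catalysis, a reaction type established for aryl bromides and α,β-unsaturated aldehydes; the diamine sequesters LiCl to suppress the racemic background addition, and the zinc–amino alcohol chelate should deliver the aryl group to the Si face of the aldehyde, which sets the future C3 as the (R) carbinol of 6.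

**Step 2**
Reactants: 6 (R)-1-(5-bromo-2,4-difluorophenyl)-3-methylbut-2-en-1-ol
Product: 8 (1S,2S)-1-(5-bromo-2,4-difluorophenyl)-3-methylbut-3-ene-1,2-diol, via hydroperoxide 7 (not isolated)
Conditions: O2, 5,10,15,20-tetraphenylporphyrin (cat.), visible light, CH2Cl2, −20 °C; then PPh3, −20 °C → rt
Reagents that add atoms: dioxygen (O=O)
Why: Hydroxy-directed Schenck ene reaction of singlet oxygen with a chiral allylic alcohol bearing a cis methyl group: 1,3-allylic strain holds the carbinol C–H in the alkene plane, hydrogen bonding steers the oxygen to the face carrying the OH so that the new C2–O bond forms threo to C3–O, a geminal methyl group supplies the hydrogen and becomes the methylene of the isopropenyl group, and PPh3 reduces the hydroperoxide without touching either stereocenter.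

**Step 3**
Reactants: 8 (1S,2S)-1-(5-bromo-2,4-difluorophenyl)-3-methylbut-3-ene-1,2-diol
Product: 10 1-{5-[(1S,2S)-1,2-dihydroxy-3-methylbut-3-en-1-yl]-2,4-difluorophenyl}ethan-1-one, via enol ether 9 (not isolated)
Conditions: tributyl(1-ethoxyvinyl)stannane, PdCl2(PPh3)2 (5 mol %), toluene, 95 °C; then 1 M HCl, THF, rt
Reagents that add atoms: tributyl(1-ethoxyvinyl)stannane (C=C(OCC)[Sn](CCCC)(CCCC)CCCC); water (O)
Why: Stille coupling of the electron-poor aryl bromide with an acetyl anion equivalent followed by mild hydrolysis of the aryl enol ether; the free diol and the 1,1-disubstituted alkene are tolerated, the C–F bonds are inert to zerovalent palladium, and the acetyl group arrives ortho to one fluorine and para to the other.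

**Step 4**
Reactants: 10 1-{5-[(1S,2S)-1,2-dihydroxy-3-methylbut-3-en-1-yl]-2,4-difluorophenyl}ethan-1-one
Product: 12 1-[(2S,3S)-3-hydroxy-6-[(4-methoxyphenyl)methoxy]-2-(prop-1-en-2-yl)-2,3-dihydro-1-benzofuran-5-yl]ethan-1-one, via fluoro dihydrobenzofuranol 11 (not isolated)
Conditions: NaH (1.2 equiv), THF (0.02 M), 0 °C → rt; then NaOCH2C6H4-4-OMe (from 4-methoxybenzyl alcohol 2 equiv + NaH 2 equiv), THF/DMF, rt → 45 °C; aq NH4Cl
Reagents that add atoms: 4-methoxybenzyl alcohol (COc1ccc(CO)cc1)
Why: Deprotonation gives the C2 alkoxide, which adds to C7a of ring A to form an anionic σ-complex whose charge is delocalised into the para C5 acetyl carbonyl, fluoride is lost to close ring B, and the added 4-methoxybenzyl oxide then displaces the remaining fluoride at C6, activated by the ortho acetyl group, through a second σ-complex. The closest known reaction types are the intramolecular SNAr etherification of 2-(2-fluoroaryl)ethanol alkoxides to 2,3-dihydrobenzofurans and the SNAr of 2- and 4-fluoroacetophenones with alkoxides. Ring B is closed in the 5-exo-trig mode, O1 attacking C7a with the attacked C7a=C7 π bond outside the new ring. No stereocenter is created: C2 and C3 keep the (S,S) configuration set in steps 1 and 2 because neither C–O bond at these carbons is broken, and the threo diol maps directly onto the cis 2,3-disubstituted ring. The step needs selectivity between the two hydroxyls, secured by ring size (C2–O gives a five-membered ring, C3–O would give a four-membered one); between the two fluorides, secured by the tether (only C7a is within reach of the C2 alkoxide); and between ring closure and intermolecular substitution, secured by dilution and by adding the external alkoxide only after closure. About one equivalent of NaH in THF in the first stage should leave the acetyl group largely un-enolised so that it can act as the activating group.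

**Step 5**
Reactants: 13 3-methylfuran-2(5H)-one
Product: 15 (4-methoxyphenyl)methyl (Z)-4-hydroxy-2-methylbut-2-enoate, via potassium hydroxy carboxylate 14 (not isolated)
Conditions: KOH (1.0 equiv), H2O/THF, 0 °C → rt; evaporate to dryness; 4-methoxybenzyl chloride, Bu4NI (cat.), DMF, rt
Reagents that add atoms: potassium hydroxide ([K+].[OH-]); 4-methoxybenzyl chloride (COc1ccc(CCl)cc1)
Why: Saponification of the butenolide, whose ring fixes the (Z) geometry, followed by O-alkylation of the carboxylate salt (lactone opening and carboxylate alkylation), which traps the hydroxy acid before it can relactonise.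

**Step 6**
Reactants: 15 (4-methoxyphenyl)methyl (Z)-4-hydroxy-2-methylbut-2-enoate
Product: 16 (4-methoxyphenyl)methyl (Z)-4-acetoxy-2-methylbut-2-enoate
Conditions: Ac2O, pyridine, DMAP (cat.), CH2Cl2, 0 °C (crude 15 used at once)
Reagents that add atoms: acetic anhydride (CC(=O)OC(C)=O)
Why: Standard acetylation of the primary allylic alcohol, which should be fast enough at 0 °C to outrun relactonisation and after which the (Z) acid can no longer close to the butenolide.

**Step 7**
Reactants: 16 (4-methoxyphenyl)methyl (Z)-4-acetoxy-2-methylbut-2-enoate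
Product: 17 (Z)-4-acetoxy-2-methylbut-2-enoic acid
Conditions: CF3CO2H, anisole, CH2Cl2, 0 °C
Reagents that add atoms: none
Why: Acidolysis of the 4-methoxybenzyl ester through the stabilised benzylic cation, scavenged by anisole, frees the carboxylic acid under conditions that leave the primary acetate and the (Z) trisubstituted alkene untouched.

**Step 8**
Reactants: 12 1-[(2S,3S)-3-hydroxy-6-[(4-methoxyphenyl)methoxy]-2-(prop-1-en-2-yl)-2,3-dihydro-1-benzofuran-5-yl]ethan-1-one; 17 (Z)-4-acetoxy-2-methylbut-2-enoic acid
Product: 19 (2S,3S)-5-acetyl-6-[(4-methoxyphenyl)methoxy]-2-(prop-1-en-2-yl)-2,3-dihydro-1-benzofuran-3-yl (Z)-4-acetoxy-2-methylbut-2-enoate, via mixed anhydride 18 (not isolated)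
Conditions: 17 (2 equiv), 2,4,6-trichlorobenzoyl chloride, Et3N, toluene, rt; then 12, toluene, 60–70 °C (no DMAP)
Reagents that add atoms: none
Why: Yamaguchi esterification through the preformed mixed anhydride, run thermally without a nucleophilic catalyst as is usual for angelate-type (Z)-2-methylbut-2-enoates so that the (Z) geometry is kept; the hindered trichlorobenzoyl carbonyl directs the C3 hydroxyl to the enoyl carbonyl, the C3–O bond is not broken so the cis configuration is retained, and the ether-protected phenol cannot compete.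

**Step 9**
Reactants: 19 (2S,3S)-5-acetyl-6-[(4-methoxyphenyl)methoxy]-2-(prop-1-en-2-yl)-2,3-dihydro-1-benzofuran-3-yl (Z)-4-acetoxy-2-methylbut-2-enoate
Product: 20 (2S,3S)-5-acetyl-6-hydroxy-2-(prop-1-en-2-yl)-2,3-dihydro-1-benzofuran-3-yl (Z)-4-acetoxy-2-methylbut-2-enoate (target)
Conditions: DDQ (1.5 equiv), CH2Cl2/pH 7 phosphate buffer (10:1), 0 °C → rt
Reagents that add atoms: none
Why: Oxidative cleavage of the 4-methoxybenzyl aryl ether by DDQ (hydride abstraction from the electron-rich benzyl group, then hydrolysis of the oxocarbenium ion) under neutral buffered conditions, which should spare the benzylic ester at C3, the allylic acetate, the (Z) enoate and the isopropenyl group, while the freed phenol is deactivated toward further oxidation by its hydrogen bond to the C5 acetyl group.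

**Compound list**

1 | 1,5-dibromo-2,4-difluorobenzene | Fc1cc(F)c(Br)cc1Br | starting material
2 | 3-methylbut-2-enal | CC(C)=CC=O | starting material
3 | (5-bromo-2,4-difluorophenyl)lithium | [Li]c1cc(Br)c(F)cc1F | intermediate
4 | (5-bromo-2,4-difluorophenyl)zinc chloride | Cl[Zn]c1cc(Br)c(F)cc1F | intermediate
5 | butyl(5-bromo-2,4-difluorophenyl)zinc | CCCC[Zn]c1cc(Br)c(F)cc1F | intermediate
6 | (R)-1-(5-bromo-2,4-difluorophenyl)-3-methylbut-2-en-1-ol | CC(C)=C[C@@H](O)c1cc(Br)c(F)cc1F | intermediate
7 | (1S,2S)-1-(5-bromo-2,4-difluorophenyl)-2-hydroperoxy-3-methylbut-3-en-1-ol | C=C(C)[C@H](OO)[C@@H](O)c1cc(Br)c(F)cc1F | intermediate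
8 | (1S,2S)-1-(5-bromo-2,4-difluorophenyl)-3-methylbut-3-ene-1,2-diol | C=C(C)[C@H](O)[C@@H](O)c1cc(Br)c(F)cc1F | intermediate
9 | (1S,2S)-1-[5-(1-ethoxyethenyl)-2,4-difluorophenyl]-3-methylbut-3-ene-1,2-diol | C=C(C)[C@H](O)[C@@H](O)c1cc(C(=C)OCC)c(F)cc1F | intermediate
10 | 1-{5-[(1S,2S)-1,2-dihydroxy-3-methylbut-3-en-1-yl]-2,4-difluorophenyl}ethan-1-one | C=C(C)[C@H](O)[C@@H](O)c1cc(C(C)=O)c(F)cc1F | intermediate
11 | 1-[(2S,3S)-6-fluoro-3-hydroxy-2-(prop-1-en-2-yl)-2,3-dihydro-1-benzofuran-5-yl]ethan-1-one | C=C(C)[C@@H]1Oc2cc(F)c(C(C)=O)cc2[C@@H]1O | intermediate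
12 | 1-[(2S,3S)-3-hydroxy-6-[(4-methoxyphenyl)methoxy]-2-(prop-1-en-2-yl)-2,3-dihydro-1-benzofuran-5-yl]ethan-1-one | C=C(C)[C@@H]1Oc2cc(OCc3ccc(OC)cc3)c(C(C)=O)cc2[C@@H]1O | intermediate
13 | 3-methylfuran-2(5H)-one | CC1=CCOC1=O | starting material
14 | potassium (Z)-4-hydroxy-2-methylbut-2-enoate | [K+].[O-]C(=O)/C(C)=C\CO | intermediate
15 | (4-methoxyphenyl)methyl (Z)-4-hydroxy-2-methylbut-2-enoate | COc1ccc(COC(=O)/C(C)=C\CO)cc1 | intermediate
16 | (4-methoxyphenyl)methyl (Z)-4-acetoxy-2-methylbut-2-enoate | COc1ccc(COC(=O)/C(C)=C\COC(C)=O)cc1 | intermediate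
17 | (Z)-4-acetoxy-2-methylbut-2-enoic acid | OC(=O)/C(C)=C\COC(C)=O | intermediate
18 | (Z)-4-acetoxy-2-methylbut-2-enoic 2,4,6-trichlorobenzoic anhydride | O=C(OC(=O)/C(C)=C\COC(C)=O)c1c(Cl)cc(Cl)cc1Cl | intermediate
19 | (2S,3S)-5-acetyl-6-[(4-methoxyphenyl)methoxy]-2-(prop-1-en-2-yl)-2,3-dihydro-1-benzofuran-3-yl (Z)-4-acetoxy-2-methylbut-2-enoate | C=C(C)[C@@H]1Oc2cc(OCc3ccc(OC)cc3)c(C(C)=O)cc2[C@@H]1OC(=O)/C(C)=C\COC(C)=O | intermediate
20 | (2S,3S)-5-acetyl-6-hydroxy-2-(prop-1-en-2-yl)-2,3-dihydro-1-benzofuran-3-yl (Z)-4-acetoxy-2-methylbut-2-enoate | C=C(C)[C@@H]1Oc2cc(O)c(C(C)=O)cc2[C@@H]1OC(=O)/C(C)=C\COC(C)=O | target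

**Step count**

Total step count: 9.
Longest linear sequence: 6 steps (steps 1, 2, 3, 4, 8, 9).

**Steps most likely to fail**

1. Step 4. During the slower second substitution, intermolecular fluoride displacement by the C3 alkoxide of another molecule and enolate-driven condensation of the acetyl group may compete, so chemoselectivity may be lost under the strongly basic one-flask conditions. The fallback sets out from 10 and comes back at 12, doing the two substitutions separately with the C3 oxygen masked. Ring closure alone with Cs2CO3 in DMSO at 50 °C should give isolated 11. Silylation (t-BuMe2SiCl, imidazole, DMF) should give 1-[(2S,3S)-3-(tert-butyldimethylsilyloxy)-6-fluoro-2-(prop-1-en-2-yl)-2,3-dihydro-1-benzofuran-5-yl]ethan-1-one F1. Displacement of the C6 fluoride with KOCH2C6H4-4-OMe (from the alcohol and KOt-Bu, THF, 0 °C → rt) should give 1-[(2S,3S)-3-(tert-butyldimethylsilyloxy)-6-[(4-methoxyphenyl)methoxy]-2-(prop-1-en-2-yl)-2,3-dihydro-1-benzofuran-5-yl]ethan-1-one F2. Desilylation (HF·pyridine, THF, 0 °C) returns to 12.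

2. Step 8. The (Z) geometry may be lost by reversible conjugate addition of base or chloride to the activated acyl species, and the hindered cis alcohol may acylate too slowly, so that forcing conditions trigger elimination toward the benzofuran. The fallback sets out from 12 and comes back at 19, building the alkene on the substrate so that no activated (Z)-acyl species is ever formed. Acylation of 12 with 2-[bis(2,2,2-trifluoroethoxy)phosphoryl]propanoic acid (EDC·HCl, DMAP, CH2Cl2) should give (2S,3S)-5-acetyl-6-[(4-methoxyphenyl)methoxy]-2-(prop-1-en-2-yl)-2,3-dihydro-1-benzofuran-3-yl 2-[bis(2,2,2-trifluoroethoxy)phosphoryl]propanoate F3, as a mixture of epimers at the phosphonate-bearing carbon. Still–Gennari olefination (KN(SiMe3)2, 18-crown-6, THF, −78 °C) with 2-oxoethyl acetate should then give 19 with the (Z) alkene set by the olefination.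

3. Step 1. Aryl transfer from the ortho-fluorinated arylzinc may be poorly face-selective, and the aryllithium may scramble by proton transfer at the position between the two fluorines. The fallback sets out from 1 and comes back at 6, reversing the polarity of the bond construction. Bromine–magnesium exchange (iPrMgCl·LiCl, THF, −20 °C) and formylation with DMF should give 5-bromo-2,4-difluorobenzaldehyde F4. A catalytic asymmetric Nozaki–Hiyama–Kishi alkenylation with 1-bromo-2-methylprop-1-ene (CrCl2 cat., NiCl2 cat., chiral oxazoline–sulfonamide ligand, Mn, Cp2ZrCl2, MeCN) should then give 6, the ligand enantiomer being chosen to deliver the (R) alcohol. This reaction adds to the aldehyde and leaves aryl halides untouched.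

**Further compounds**

F1 | step 4 | 1-[(2S,3S)-3-(tert-butyldimethylsilyloxy)-6-fluoro-2-(prop-1-en-2-yl)-2,3-dihydro-1-benzofuran-5-yl]ethan-1-one | C=C(C)[C@@H]1Oc2cc(F)c(C(C)=O)cc2[C@@H]1O[Si](C)(C)C(C)(C)C
F2 | step 4 | 1-[(2S,3S)-3-(tert-butyldimethylsilyloxy)-6-[(4-methoxyphenyl)methoxy]-2-(prop-1-en-2-yl)-2,3-dihydro-1-benzofuran-5-yl]ethan-1-one | C=C(C)[C@@H]1Oc2cc(OCc3ccc(OC)cc3)c(C(C)=O)cc2[C@@H]1O[Si](C)(C)C(C)(C)C
F3 | step 8 | (2S,3S)-5-acetyl-6-[(4-methoxyphenyl)methoxy]-2-(prop-1-en-2-yl)-2,3-dihydro-1-benzofuran-3-yl 2-[bis(2,2,2-trifluoroethoxy)phosphoryl]propanoate | C=C(C)[C@@H]1Oc2cc(OCc3ccc(OC)cc3)c(C(C)=O)cc2[C@@H]1OC(=O)C(C)P(=O)(OCC(F)(F)F)OCC(F)(F)F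
F4 | step 1 | 5-bromo-2,4-difluorobenzaldehyde | O=Cc1cc(Br)c(F)cc1F
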